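**Retrosynthetic overview**
- Ring C is formed last. The target comes from acid cyclisation and loss of methanol from a 1-(2,6-dihydroxyaryl)-2-aryl-3,3-dimethoxypropan-1-one. Ring A is symmetric, so either hydroxyl gives the same product.
- The acetal comes from an oxidative 1,2-aryl shift, with Tl(NO3)3, of a fully benzyl-protected chalcone.
- The chalcone comes from a Claisen–Schmidt aldol condensation of the ring A acetophenone with the ring B benzaldehyde. This key C–C bond becomes C2–C3 of the isoflavone.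
- The ring A ketone is made from 1,2,3-trimethoxybenzene by dibromination, borylation/oxidation, C-acetylation and benzylation.
- The ring B aldehyde is made from 2,3-dihydroxybenzaldehyde by 3-O-benzylation and then 2-O-methylation.

Assumption: the target has no stereocentre and no stable chiral axis, so it is one achiral compound and needs no asymmetric step. Stereocentres that arise in intermediates are racemic and are erased before the end.

**Route**

Step 1
Reactants: 1 1,2,3-trimethoxybenzene
Product: 2 1,5-dibromo-2,3,4-trimethoxybenzene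
Conditions: NBS (2.1 equiv), MeCN, 0 °C to rt, 16 h
Reagents that add atoms: N-bromosuccinimide O=C1CCC(=O)N1Br
Why: In this electrophilic aromatic bromination, C4 and C6 are each ortho to one methoxy and para to another, whereas C5 is activated only by the twisted central methoxy, so the 4,6-dibromide forms.

Step 2
Reactants: 2 1,5-dibromo-2,3,4-trimethoxybenzene
Product: 3 2,2'-(4,5,6-trimethoxybenzene-1,3-diyl)bis(4,4,5,5-tetramethyl-1,3,2-dioxaborolane)
Conditions: B2pin2 (2.6 equiv), PdCl2(dppf) (5 mol %), KOAc (6 equiv), 1,4-dioxane, 90 °C, 16 h, N2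
Reagents that add atoms: bis(pinacolato)diboron CC1(C)OB(OC1(C)C)B1OC(C)(C)C(C)(C)O1
Why: In this double Miyaura borylation, zerovalent palladium inserts into each C–Br bond and acetate-assisted transmetalation with the diboron fixes boron exactly where oxygen is needed.

Step 3
Reactants: 3 2,2'-(4,5,6-trimethoxybenzene-1,3-diyl)bis(4,4,5,5-tetramethyl-1,3,2-dioxaborolane)
Product: 4 4,5,6-trimethoxybenzene-1,3-diol
Conditions: 30% aq H2O2 (5 equiv), 1 M NaOH (2.5 equiv), THF, 0 °C, 1 h, N2; Na2SO3 quench; 1 M HCl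
Reagents that add atoms: hydrogen peroxide OO
Why: In this boronate oxidation, hydroperoxide adds to boron and the aryl group migrates from boron to oxygen at the same carbon, and the short, cold, oxygen-free protocol protects the electron-rich diol.

Step 4
Reactants: 4 4,5,6-trimethoxybenzene-1,3-diol
Product: 5 1-(2,6-dihydroxy-3,4,5-trimethoxyphenyl)ethan-1-one
Conditions: AcOH (3 equiv), BF3·OEt2 (ca. 10 equiv, neat), 85 °C, 2 h; ice-water
Reagents that add atoms: acetic acid CC(=O)O
Why: This Friedel–Crafts C-acylation (with Fries-type transfer of any O-acetate) can only occur at the single free ring carbon between the two hydroxyls, and no methoxy group sits ortho to the new carbonyl to be cleaved.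

Step 5
Reactants: 5 1-(2,6-dihydroxy-3,4,5-trimethoxyphenyl)ethan-1-one
Product: 6 1-[2,6-bis(benzyloxy)-3,4,5-trimethoxyphenyl]ethan-1-one
Conditions: BnBr (2.6 equiv), K2CO3 (4 equiv), Bu4NI (5 mol %), DMF, 70 °C, 12 h
Reagents that add atoms: benzyl bromide BrCc1ccccc1
Why: This Williamson ether synthesis masks both chelated phenols, the fully substituted ring rules out C-alkylation, and ring A is thereby shielded from the later oxidant.

Step 6
Reactants: 7 2,3-dihydroxybenzaldehyde
Product: 9 3-(benzyloxy)-2-hydroxybenzaldehyde, via disodium dianion 8 (not isolated)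
Conditions: NaH (2.2 equiv), DMSO, 20 °C, 1 h; BnBr (1.0 equiv), 20 °C, 16 h; 1 M HCl
Reagents that add atoms: benzyl bromide BrCc1ccccc1; sodium hydride [Na+].[H-] (supplies only the sodium of 8)
Why: This is a regioselective Williamson alkylation of the catecholate dianion, in which the 2-oxide is delocalised into the aldehyde and the 3-oxide is therefore the more nucleophilic site for one equivalent of halide.

Step 7
Reactants: 9 3-(benzyloxy)-2-hydroxybenzaldehyde
Product: 10 3-(benzyloxy)-2-methoxybenzaldehyde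
Conditions: MeI (1.5 equiv), K2CO3 (2 equiv), DMF, rt, 6 h
Reagents that add atoms: iodomethane CI
Why: Williamson O-methylation of the one remaining phenol sets the 2'-OMe/3'-O pattern unambiguously.

Step 8
Reactants: 6 1-[2,6-bis(benzyloxy)-3,4,5-trimethoxyphenyl]ethan-1-one; 10 3-(benzyloxy)-2-methoxybenzaldehyde
Product: 12 (E)-1-[2,6-bis(benzyloxy)-3,4,5-trimethoxyphenyl]-3-[3-(benzyloxy)-2-methoxyphenyl]prop-2-en-1-one, via aldol adduct 11 (not isolated)
Conditions: KOH (50% aq, 8 equiv), EtOH–THF (3:1), rt, 36 h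
Reagents that add atoms: none
Why: In this Claisen–Schmidt aldol condensation the methyl ketone enolate, which carries no deactivating phenoxide, adds to the non-enolisable aldehyde, and E1cB dehydration of the racemic carbinol gives the thermodynamically favoured E-enone.

Step 9
Reactants: 12 (E)-1-[2,6-bis(benzyloxy)-3,4,5-trimethoxyphenyl]-3-[3-(benzyloxy)-2-methoxyphenyl]prop-2-en-1-one
Product: 13 1-[2,6-bis(benzyloxy)-3,4,5-trimethoxyphenyl]-2-[3-(benzyloxy)-2-methoxyphenyl]-3,3-dimethoxypropan-1-one (racemic)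
Conditions: Tl(NO3)3·3H2O (1.2 equiv), MeOH–HC(OMe)3–CH2Cl2 (2:1:1), rt, 6 h; filter; aq NaHCO3
Reagents that add atoms: methanol CO
Why: In this oxidative chalcone rearrangement, methoxythallation by trivalent thallium is followed by loss of monovalent thallium with a 1,2-shift of the ortho-methoxy-activated ring B aryl to the alpha carbon, methanol traps the oxocarbenium ion, and the new C2 stereocentre is racemic and is erased in step 11.

Step 10
Reactants: 13 1-[2,6-bis(benzyloxy)-3,4,5-trimethoxyphenyl]-2-[3-(benzyloxy)-2-methoxyphenyl]-3,3-dimethoxypropan-1-one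
Product: 14 1-(2,6-dihydroxy-3,4,5-trimethoxyphenyl)-2-(3-hydroxy-2-methoxyphenyl)-3,3-dimethoxypropan-1-one (racemic)
Conditions: H2 (1 atm), Pd/C (10 wt %), EtOAc–MeOH (1:1), rt, 4 h
Reagents that add atoms: none
Why: Catalytic hydrogenolysis cleaves the three benzyl ethers while the acetal, the hindered ketone and the methyl ethers stay intact, and doing it before ring C exists removes any risk of reducing the C2–C3 double bond.

Step 11
Reactants: 14 1-(2,6-dihydroxy-3,4,5-trimethoxyphenyl)-2-(3-hydroxy-2-methoxyphenyl)-3,3-dimethoxypropan-1-one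
Product: 16 5,3'-dihydroxy-6,7,8,2'-tetramethoxyisoflavone, via 2-methoxyisoflavanone 15 (not isolated)
Conditions: 10% aq HCl–MeOH (1:5), reflux, 2 h
Reagents that add atoms: none
Why: In this acid-catalysed acetal cyclisation–elimination, either of the two equivalent ring A hydroxyls adds to the oxocarbenium ion to close ring C, and loss of methanol gives the conjugated chromen-4-one, which removes all transient stereocentres and leaves the other hydroxyl as the chelated 5-OH.

**Compound list**

1 | 1,2,3-trimethoxybenzene | COc1cccc(OC)c1OC | starting material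
2 | 1,5-dibromo-2,3,4-trimethoxybenzene | COc1c(Br)cc(Br)c(OC)c1OC | intermediate
3 | 2,2'-(4,5,6-trimethoxybenzene-1,3-diyl)bis(4,4,5,5-tetramethyl-1,3,2-dioxaborolane) | COc1c(B2OC(C)(C)C(C)(C)O2)cc(B2OC(C)(C)C(C)(C)O2)c(OC)c1OC | intermediate
4 | 4,5,6-trimethoxybenzene-1,3-diol | COc1c(O)cc(O)c(OC)c1OC | intermediate
5 | 1-(2,6-dihydroxy-3,4,5-trimethoxyphenyl)ethan-1-one | CC(=O)c1c(O)c(OC)c(OC)c(OC)c1O | intermediate
6 | 1-[2,6-bis(benzyloxy)-3,4,5-trimethoxyphenyl]ethan-1-one | CC(=O)c1c(OCc2ccccc2)c(OC)c(OC)c(OC)c1OCc1ccccc1 | intermediate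
7 | 2,3-dihydroxybenzaldehyde | O=Cc1cccc(O)c1O | starting material
8 | disodium 3-formylbenzene-1,2-diolate (not isolated) | [Na+].[Na+].[O-]c1cccc(C=O)c1[O-] | intermediate
9 | 3-(benzyloxy)-2-hydroxybenzaldehyde | O=Cc1cccc(OCc2ccccc2)c1O | intermediate
10 | 3-(benzyloxy)-2-methoxybenzaldehyde | COc1c(C=O)cccc1OCc1ccccc1 | intermediate
11 | 1-[2,6-bis(benzyloxy)-3,4,5-trimethoxyphenyl]-3-[3-(benzyloxy)-2-methoxyphenyl]-3-hydroxypropan-1-one (racemic, not isolated) | COc1c(OCc2ccccc2)cccc1C(O)CC(=O)c1c(OCc2ccccc2)c(OC)c(OC)c(OC)c1OCc1ccccc1 | intermediate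
12 | (E)-1-[2,6-bis(benzyloxy)-3,4,5-trimethoxyphenyl]-3-[3-(benzyloxy)-2-methoxyphenyl]prop-2-en-1-one | COc1c(OCc2ccccc2)cccc1/C=C/C(=O)c1c(OCc2ccccc2)c(OC)c(OC)c(OC)c1OCc1ccccc1 | intermediate
13 | 1-[2,6-bis(benzyloxy)-3,4,5-trimethoxyphenyl]-2-[3-(benzyloxy)-2-methoxyphenyl]-3,3-dimethoxypropan-1-one (racemic) | COC(OC)C(C(=O)c1c(OCc2ccccc2)c(OC)c(OC)c(OC)c1OCc1ccccc1)c1cccc(OCc2ccccc2)c1OC | intermediate
14 | 1-(2,6-dihydroxy-3,4,5-trimethoxyphenyl)-2-(3-hydroxy-2-methoxyphenyl)-3,3-dimethoxypropan-1-one (racemic) | COC(OC)C(C(=O)c1c(O)c(OC)c(OC)c(OC)c1O)c1cccc(O)c1OC | intermediate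
15 | 5-hydroxy-3-(3-hydroxy-2-methoxyphenyl)-2,6,7,8-tetramethoxychroman-4-one (racemic diastereomer mixture, not isolated) | COC1Oc2c(OC)c(OC)c(OC)c(O)c2C(=O)C1c1cccc(O)c1OC | intermediate
16 | 5,3'-dihydroxy-6,7,8,2'-tetramethoxyisoflavone, i.e. 5-hydroxy-3-(3-hydroxy-2-methoxyphenyl)-6,7,8-trimethoxy-4H-chromen-4-one (achiral) | COc1c(O)cccc1-c1coc2c(OC)c(OC)c(OC)c(O)c2c1=O | target

**Totals**
- Total step count: 11.
- Longest linear sequence: 9 steps (steps 1–5, then 8–11).

**Steps most likely to fail**

Step 9 (oxidative aryl shift). Ring B carries only an ortho donor, so migration may be slow. Trivalent thallium could also attack the pentaalkoxy ring A.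
The fallback sets out from chalcone 12. Weitz–Scheffer epoxidation (30% H2O2, NaOH, MeOH–THF, 0 °C to rt) gives the racemic trans chalcone epoxide F1. BF3·OEt2 (CH2Cl2, −10 to 0 °C, short contact) opens it at the benzylic carbon and triggers a 1,2-aroyl shift to the alpha-formyl deoxybenzoin F2. Hydrogenolysis (H2, Pd/C, EtOAc) frees the phenols, one of which closes onto the aldehyde to give the 2-hydroxyisoflavanone F3. Brief warming in HCl–MeOH dehydrates it, and the route is rejoined at 16.

Step 2 (double borylation). The electron-rich, ortho-substituted dibromide may stop at the monoboronate or undergo protodehalogenation. The diol that follows is also oxidation-sensitive.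
The fallback sets out from dibromide 2. Ullmann-type double methoxylation (NaOMe 6 equiv, CuI 20 mol %, DMF–MeOH, 110 °C) gives pentamethoxybenzene F4. Friedel–Crafts acetylation (AcCl, AlCl3 2.5 equiv, CH2Cl2, 0 °C to rt) passes through pentamethoxyacetophenone F5. This loses one ortho methyl in the flask by chelation and gives 2-hydroxy-3,4,5,6-tetramethoxyacetophenone F6. BCl3 (3 equiv, CH2Cl2, 0 °C to rt) then removes the second carbonyl-flanking methyl. The route is rejoined at 5, bypassing steps 2–4.

Step 6 (regioselective monobenzylation). The 2-O-benzyl and dibenzyl ethers may contaminate the product.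
The fallback sets out from 7. Exhaustive benzylation (BnBr 2.5 equiv, K2CO3, DMF, 60 °C) gives 2,3-bis(benzyloxy)benzaldehyde F7. MgBr2·OEt2 (toluene–Et2O, reflux) then cleaves only the benzyl ether chelated to the aldehyde carbonyl, and the route is rejoined at 9.

**Further compounds**

F1 | step 9 | [2,6-bis(benzyloxy)-3,4,5-trimethoxyphenyl]{trans-3-[3-(benzyloxy)-2-methoxyphenyl]oxiran-2-yl}methanone (racemic, one enantiomer drawn) | O=C([C@H]1O[C@@H]1c1cccc(OCc2ccccc2)c1OC)c1c(OCc2ccccc2)c(OC)c(OC)c(OC)c1OCc1ccccc1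
F2 | step 9 | 3-[2,6-bis(benzyloxy)-3,4,5-trimethoxyphenyl]-2-[3-(benzyloxy)-2-methoxyphenyl]-3-oxopropanal (racemic) | O=CC(C(=O)c1c(OCc2ccccc2)c(OC)c(OC)c(OC)c1OCc1ccccc1)c1cccc(OCc2ccccc2)c1OC
F3 | step 9 | 2,5-dihydroxy-3-(3-hydroxy-2-methoxyphenyl)-6,7,8-trimethoxychroman-4-one (racemic diastereomer mixture) | OC1Oc2c(OC)c(OC)c(OC)c(O)c2C(=O)C1c1cccc(O)c1OC
F4 | step 2 | pentamethoxybenzene | COc1cc(OC)c(OC)c(OC)c1OC
F5 | step 2 | 1-(2,3,4,5,6-pentamethoxyphenyl)ethan-1-one | CC(=O)c1c(OC)c(OC)c(OC)c(OC)c1OC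
F6 | step 2 | 1-(2-hydroxy-3,4,5,6-tetramethoxyphenyl)ethan-1-one | CC(=O)c1c(O)c(OC)c(OC)c(OC)c1OC
F7 | step 6 | 2,3-bis(benzyloxy)benzaldehyde | O=Cc1cccc(OCc2ccccc2)c1OCc1ccccc1
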